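You read this flask at 20 min, so what counts is the difference of the two products at that time, a small gap on a large sum. Reckon the gap as a correction and leave the sum to the readings.

| setting | Thursday's | flask |
|---|---|---|
| left-handed substrate | 0.61 M | 0.91 M |
| right-handed substrate | 0.61 M | 0.91 M |
| partner | 2.27 M | 2.27 M |
| remark | run made earlier |  |
| time |  | 20 min |

- Thursday's (time / min: left-handed product / %, right-handed product / %): 3.00: 37.9, 29.7; 6.00: 41.8, 38.0; 8.00: 44.9, 40.1; 12.0: 47.5, 43.1; 15.0: 47.4, 45.4; 20.0: 49.6, 46.3

(standard deviation of a reading: 1 percentage point)

- excess of left-handed product over right-handed product in the product at 25 s
- excess of left-handed product over right-handed product in the product at 20 min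
- part of the left-handed substrate and right-handed substrate charged together that has reacted at 20 min

- partner is single-handed; left-handed substrate and right-handed substrate are mirror images of each other, charged as a racemate, each of them at the stated concentration
- what has gone into achiral form counts as reacted
- an excess is the difference of the two amounts in percent of their sum
- an excess is below zero if the other one leads
- the handed part of partner does not stay in what it makes, so the products of the two hands are mirror images too

How large is the gap? In Thursday's run the left-handed product leads the right-handed product by 8.2 percentage points at 3.00 min and by 3.3 points at 20.0 min, each with a scatter of 1.4 points.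

How fast does it fade? If the fading is exponential, these two readings give the gap-fading constant, the natural logarithm of the ratio of the two gaps divided by the time between them, as 0.0535 /min. That is a half-life of 13.0 min, read from one run.

What does this flask get? Its partner charge equals Thursday's, but its substrate charge is higher, at 0.91 M against 0.61 M; the same gap, fading at the same constant, is therefore my assumption and nothing more. Fading to 20 min simply returns Thursday's last gap, and dividing that by Thursday's product share of 95.9% gives my excess of 3.44%.

The forecast gives 16% at 25 s, then 5% and 87% reacted at 20 min, adding “The partner runs short, so the flask finishes less completely than Thursday's run.”, and its late excess stands above mine.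

The flask gives 20.7% at 25 s, then 2.56% and 96.1% reacted at 20 min. The flask's excess of 4.91% at 10.0 min, on a product share of 83.9%, is a gap of 4.1 points; fading that gap at 0.0535 /min up to 20 min and dividing by the flask's product share of 92.9% then gives 2.60%.

    partner → decomposition product (k = 4.64 × 10⁻⁶ /s)
    partner + left-handed substrate → left-handed product (k = 0.00515 /M/s)
    left-handed substrate ⇌ achiral form (K = 1.00, k = 0.00169 /s)
    partner + right-handed substrate → right-handed product (k = 0.00321 /M/s)
    left-handed product ⇌ right-handed product (k = 4.33 × 10⁻⁴ /s)
    right-handed substrate ⇌ achiral form (K = 1.00, k = 0.00169 /s)

A neighbour flask holds 1.4 M of partner, its other charges and its time as in this flask. Thursday's gap, faded at 0.0535 /min to 20 min and divided by that neighbour's product share of 71.3%, gives an excess of 4.63%. The computed value for the neighbour is 5.56%.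

All runs stem from a simulated flask for an exercise; scatter was added.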